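## Retrosynthetic overview

- The strategy rests on ring D being a 4,6-dialkylated pyrogallol. At C4a' and C6' it carries two homologous, equally configured aryl-C3 chains (C4'–C3'–C2'–ring E and C4–C3–C2–ring B), each flanked by a ring D oxygen (O1' and the 7'-oxygen). The interflavan bond C4–C6' is therefore only the second arm, and both arms are grown at once from one ring D dialdehyde.
- Last C–C disconnection: C4–C4a (ring C), by attack of ring A on an orthoester-derived acetoxonium ion at C4 with inversion. Before it: C2–O1 (ring A as aryl ether) and C2'–O1' (ring F), both by invertive opening of threo cis-epoxy alcohols.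
- Stereocentres: C4 and C4' from a double catalytic asymmetric alkynylation; C2, C3, C2', C3' from hydroxyl-directed epoxidation of two Z-alkenes.
- Ring order: rings A, B, D and E are bought benzene rings; ring F closes first, ring C last.

Key step: step 16

Remarks on the chemistry (assumptions):
- Locants follow flavan numbering throughout, unprimed for the upper unit (rings A, B, C) and primed for the lower unit (rings D, E, F), also in open-chain precursors. The target is read as 2R,3R,4S / 2'R,3'R,4'S, both units 2,3-cis-3,4-trans.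
- The descriptor at C4 reads R while O7' is benzylated and S in the target, and those at C3 and C3' change with acylation, in each case without any change in space.
- (R,R)-ProPhenol is assumed to send the zinc acetylide to the Re face of both formyl groups; if the sense on this dialdehyde is the opposite, the (S,S)-ligand is taken.
- O1' is carried as its triisopropylsilyl ether and unmasked only after the epoxidation, so that no free ortho- or para-hydroxybenzylic alcohol meets peracid.

## Route

Step 1
Reactants: 1 2,3,4-trihydroxybenzaldehyde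
Product: 2 2,3,4-tris(benzyloxy)benzaldehyde
Conditions: BnBr (3.5 equiv), K2CO3, DMF, 60 °C
Reagents that add atoms: benzyl bromide, BrCc1ccccc1
Why: Williamson etherification under carbonate base; exhaustive benzylation avoids a selectivity problem among the three phenols, and the surplus ortho benzyl group is taken off in step 2.

Step 2
Reactants: 2 2,3,4-tris(benzyloxy)benzaldehyde
Product: 3 3,4-bis(benzyloxy)-2-hydroxybenzaldehyde
Conditions: MgBr2·OEt2 (1.5 equiv), toluene/Et2O, 80 °C; then 1 M HCl
Reagents that add atoms: none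
Why: Chelation-controlled Lewis acid ether cleavage: MgBr2 held between the formyl oxygen and the ortho ether oxygen delivers bromide to that benzyl group only, which frees the 2-OH (the later O1') and keeps the benzyl ethers of the later 7'- and 8'-oxygens.

Step 3
Reactants: 3 3,4-bis(benzyloxy)-2-hydroxybenzaldehyde
Product: 4 3,4-bis(benzyloxy)-5-bromo-2-hydroxybenzaldehyde
Conditions: NBS (1.05 equiv), MeCN, 0 °C to rt, dark
Reagents that add atoms: N-bromosuccinimide, O=C1CCC(=O)N1Br
Why: Electrophilic aromatic bromination; position 5 (the later C6') is para to the free hydroxyl, ortho to a benzyloxy group and meta to the formyl group, whereas position 6 is ortho to the formyl group and has only one para ether oxygen.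

Step 4
Reactants: 4 3,4-bis(benzyloxy)-5-bromo-2-hydroxybenzaldehyde
Product: 5 3,4-bis(benzyloxy)-5-bromo-2-[(triisopropylsilyl)oxy]benzaldehyde
Conditions: iPr3SiOTf (1.3 equiv), 2,6-lutidine, CH2Cl2, 0 °C
Reagents that add atoms: triisopropylsilyl triflate, CC(C)[Si](OS(=O)(=O)C(F)(F)F)(C(C)C)C(C)C
Why: O-silylation of a hindered, hydrogen-bonded phenol with a silyl triflate; the triisopropylsilyl ether is chosen because it should survive carbonate in warm DMF and zinc alkoxides yet leave with buffered fluoride.

Step 5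
Reactants: 5 3,4-bis(benzyloxy)-5-bromo-2-[(triisopropylsilyl)oxy]benzaldehyde
Product: 6 4,5-bis(benzyloxy)-6-[(triisopropylsilyl)oxy]benzene-1,3-dicarbaldehyde
Conditions: Pd(OAc)2 (3 mol %), Ph2P(CH2)4PPh2 (4.5 mol %), N-formylsaccharin (1.5 equiv), Et3SiH (1.3 equiv), Na2CO3 (1.5 equiv), DMF, 80 °C
Reagents that add atoms: N-formylsaccharin (CO source), O=CN1C(=O)c2ccccc2S1(=O)=O
Why: Palladium-catalysed reductive carbonylation of an aryl bromide: CO released from the formyl amide by carbonate inserts into the aryl–palladium bond and the acyl complex is reduced by the silane, which the existing aldehyde and the silyl ether should tolerate.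

Step 6
Reactants: 7 4-iodophenol
Product: 8 4-iodophenyl pivalate
Conditions: PivCl (1.1 equiv), Et3N, DMAP (cat.), CH2Cl2, 0 °C to rt
Reagents that add atoms: pivaloyl chloride, CC(C)(C)C(Cl)=O
Why: O-acylation; the pivalate makes rings B and E too electron-poor to assist benzylic ionisation at C2 and C2' later, and it should withstand the organozinc, fluoride and Lewis acid steps.

Step 7
Reactants: 8 4-iodophenyl pivalate; 9 trimethylsilylacetylene
Product: 10 4-[(trimethylsilyl)ethynyl]phenyl pivalate
Conditions: PdCl2(PPh3)2 (2 mol %), CuI (4 mol %), Et3N, THF, rt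
Reagents that add atoms: none
Why: Sonogashira coupling of an aryl iodide with a terminal alkyne, mild enough at room temperature to leave the aryl ester alone.

Step 8
Reactants: 10 4-[(trimethylsilyl)ethynyl]phenyl pivalate
Product: 11 4-ethynylphenyl pivalate
Conditions: Bu4NF (1.1 equiv), AcOH (1.2 equiv), THF, 0 °C
Reagents that add atoms: none
Why: Fluoride-induced C-desilylation of the alkynylsilane, buffered with acetic acid so that the aryl pivalate is not cleaved by base.

Step 9
Reactants: 6 4,5-bis(benzyloxy)-6-[(triisopropylsilyl)oxy]benzene-1,3-dicarbaldehyde; 11 4-ethynylphenyl pivalate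
Product: 13 (4R,4'R)-bis-propargylic alcohol on ring D, via methylzinc 4-(pivaloyloxy)phenylacetylide 12 (not isolated)
Conditions: 11 (5.6 equiv), ZnMe2 (5.9 equiv), (R,R)-ProPhenol (20 mol %), Ph3PO (40 mol %), toluene, 0 °C; then 6, 4 °C; sat. aq. NH4Cl
Reagents that add atoms: dimethylzinc, C[Zn]C (methylzinc unit of intermediate 12 only; none of its atoms remain in 13)
Why: Catalytic asymmetric alkynylation of aldehydes by a zinc acetylide under the catalyst formed from ZnMe2 and ProPhenol; both formyl groups should be attacked on the Re face under catalyst control, which sets C4 and C4' as R, and running the same event twice on one molecule diverts most wrong-sense additions into separable diastereomers.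

Step 10
Reactants: 13 (4R,4'R)-bis-propargylic alcohol
Product: 14 (4R,4'R)-bis-(Z)-allylic alcohol, O1' still silylated
Conditions: H2 (1 atm), Pd/CaCO3 poisoned with Pb(OAc)2, quinoline, EtOAc, rt, stopped after 2 equiv H2
Reagents that add atoms: none
Why: Syn semihydrogenation of both alkynes on the poisoned palladium surface gives the two Z-alkenes, and the benzyl ethers and the activated carbinols should not be touched by this catalyst.

Step 11
Reactants: 14 (4R,4'R)-bis-(Z)-allylic alcohol
Product: 15 bis-(threo cis-epoxy alcohol), O1' still silylated (2S,3R,4S,2'S,3'R,4'S)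
Conditions: mCPBA (3 equiv), NaHCO3, CH2Cl2, 0 °C to rt
Reagents that add atoms: meta-chloroperbenzoic acid, OOC(=O)c1cccc(Cl)c1
Why: Hydroxyl-directed peracid epoxidation; in each Z-allylic alcohol allylic 1,3-strain holds the carbinol hydrogen in the alkene plane, so the hydrogen-bonded peracid should attack one face only and give the threo cis-epoxy alcohol, which sets C3 and C3' (R) and the pre-inversion C2 and C2' (S) from the carbinols.

Step 12
Reactants: 15 bis-(threo cis-epoxy alcohol) silyl ether
Product: 16 bis-(threo cis-epoxy alcohol) with free O1' phenol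
Conditions: Bu4NF (1.2 equiv), AcOH (1.5 equiv), THF, 0 °C; used at once
Reagents that add atoms: none
Why: Fluoride cleavage of the aryl silyl ether; the acetic acid buffer keeps the freed phenol protonated, so that neither epoxide should open and no quinone methide should form from the ortho- and para-hydroxybenzylic carbinols.

Step 13
Reactants: 17 pyrogallol
Product: 18 2,2-diphenyl-1,3-benzodioxol-4-ol
Conditions: Ph2CCl2 (1.0 equiv), neat, 170 °C
Reagents that add atoms: dichlorodiphenylmethane, ClC(Cl)(c1ccccc1)c1ccccc1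
Why: Ketalisation of a catechol pair with a geminal dichloride; two adjacent hydroxyls are bridged as the diphenylmethylene ketal (the later 7- and 8-oxygens) and the third stays free as the later O1.

Step 14
Reactants: 16 bis-(threo cis-epoxy alcohol) with free O1' phenol; 18 2,2-diphenyl-1,3-benzodioxol-4-ol
Product: 20 ring F flavan-3,4-diol carrying the ring A aryl ether diol arm (2R,3R,4S,2'R,3'R,4'S), via ring F epoxy alcohol 19 (not isolated)
Conditions: Ti(OiPr)4 (3 equiv) premixed with 18 (6 equiv) in toluene, iPrOH removed in vacuo; then 16, toluene, rt to 50 °C; aq. tartaric acid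
Reagents that add atoms: none
Why: Titanium-alkoxide-mediated opening of 2,3-epoxy alcohols at the distal carbon by oxygen nucleophiles; chelation of carbinol and epoxide oxygen and the benzylic character of C2 and C2' direct attack there, the internal phenol closing ring F in a six-membered endo mode and the aryloxide of 18 opening the other arm, both by SN2 inversion (S to R), which the electron-poor rings B and E should keep clean.

Step 15
Reactants: 20 ring F flavan-3,4-diol carrying the ring A aryl ether diol arm
Product: 22 cyclic orthoacetate of the C3,C4 diol with ring F as 3',4'-diacetate, via cyclic orthoacetate 3',4'-diol 21 (not isolated)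
Conditions: MeC(OMe)3 (1.3 equiv), PPTS (5 mol %), CH2Cl2, rt; evaporate; Ac2O, pyridine, DMAP (cat.), 0 °C to rt
Reagents that add atoms: trimethyl orthoacetate, COC(C)(OC)OC; acetic anhydride, CC(=O)OC(C)=O
Why: Acid-catalysed orthoester exchange followed by O-acetylation; only the open-chain threo diol can bridge to a five-membered cyclic orthoester (trans-4,5-disubstituted, orthoester carbon as an inconsequential mixture), whereas the trans-diaxial 3',4'-diol of the ring F half-chair cannot and is acetylated.

Step 16
Reactants: 22 cyclic orthoacetate of the C3,C4 diol with ring F as 3',4'-diacetate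
Product: 24 fully protected dimer with ring C closed (2R,3R,4R,2'R,3'S,4'S), via dioxolan-2-ylium triflate 23 (not isolated)
Conditions: Me3SiOTf (1.05 equiv), 2,6-di-tert-butyl-4-methylpyridine (1.5 equiv), CH2Cl2 (0.005 M), −78 to −30 °C
Reagents that add atoms: trimethylsilyl triflate, C[Si](C)(C)OS(=O)(=O)C(F)(F)F (triflate counter-ion of intermediate 23 only)
Why: Proposed new method: Me3SiOTf removes methoxide from the orthoacetate to give the trans-4,5-disubstituted 2-methyl-1,3-dioxolan-2-ylium ion 23, whose C4–O bond is loosened by ring D (7'-OBn ortho, O1' para), and C4a of ring A (ortho to O1, para to O7) attacks C4 anti to that oxygen in an intramolecular Friedel–Crafts alkylation that leaves C3 as its acetate; the closest known reaction types are the invertive opening of orthoester-derived acetoxonium ions at the benzylic carbon by halide (diol to halohydrin ester) and the 3,4-trans-selective Lewis acid arylation of 3-O-acyl flavan C4 electrophiles, the untested element being a tethered arene as nucleophile toward an orthoester-derived ion. Ring C closes in a six-membered mode that is exo-tet for the departing oxygen and endo for the dioxolanylium ring (C3 and C4 both enter ring C), and the C2–C3–C4–nucleophile torsion of about sixty degrees that backside attack needs is already present in the cation. The new stereocentre C4 is set by inversion, which places ring D trans to the 3-acetoxy group; should the C4–O bond break ahead of attack, the bridging acetate still covers the face syn to O3. The step needs ionisation at C4 and not at C4', C2 or C2': only the open-chain diol carries the orthoester and it consumes the single equivalent of Me3SiOTf, the neutral 4'-acetate is a far poorer leaving group, the pivalates keep rings B and E from assisting benzylic ionisation, and the hindered pyridine takes up the triflic acid. Regiochemistry on ring A is secured because C4a is the only free position ortho to O1, so that only the six-membered ring C can form.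

Step 17
Reactants: 24 fully protected dimer
Product: 25 dimer bearing only the two benzyl ethers and the diphenylmethylene ketal (2R,3R,4R,2'R,3'R,4'S)
Conditions: LiAlH4 (excess), THF, 0 °C, argon; aq. KNaC4H4O6
Reagents that add atoms: none
Why: Hydride reduction cleaves the three acetates and the two aryl pivalates in one operation without base-mediated opening of the C2–O1 ethers, and the ethers and the ketal are inert to it.

Step 18
Reactants: 25 dimer bearing only the two benzyl ethers and the diphenylmethylene ketal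
Product: 26 target CNP0391561.3 (2R,3R,4S,2'R,3'R,4'S)
Conditions: H2 (1 atm), Pd(OH)2/C (20 wt %), THF/MeOH 1:1, rt, monitored and stopped at complete debenzylation; filtration under argon
Reagents that add atoms: none
Why: Hydrogenolysis of the two aryl benzyl ethers and of the diphenylmethylene ketal (as diphenylmethane) in neutral solvent, where the benzylic C2–O1, C2'–O1' and C4'–OH bonds should react much more slowly.

## Compound list

1 | 2,3,4-trihydroxybenzaldehyde | O=Cc1ccc(O)c(O)c1O | starting material
2 | 2,3,4-tris(benzyloxy)benzaldehyde | O=Cc1ccc(OCc2ccccc2)c(OCc2ccccc2)c1OCc1ccccc1 | intermediate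
3 | 3,4-bis(benzyloxy)-2-hydroxybenzaldehyde | O=Cc1ccc(OCc2ccccc2)c(OCc2ccccc2)c1O | intermediate
4 | 3,4-bis(benzyloxy)-5-bromo-2-hydroxybenzaldehyde | O=Cc1cc(Br)c(OCc2ccccc2)c(OCc2ccccc2)c1O | intermediate
5 | 3,4-bis(benzyloxy)-5-bromo-2-[(triisopropylsilyl)oxy]benzaldehyde | O=Cc1cc(Br)c(OCc2ccccc2)c(OCc2ccccc2)c1O[Si](C(C)C)(C(C)C)C(C)C | intermediate
6 | 4,5-bis(benzyloxy)-6-[(triisopropylsilyl)oxy]benzene-1,3-dicarbaldehyde (ring D; formyl carbons are C4' next to the silyloxy group and C4 next to a benzyloxy group) | O=Cc1cc(C=O)c(OCc2ccccc2)c(OCc2ccccc2)c1O[Si](C(C)C)(C(C)C)C(C)C | intermediate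
7 | 4-iodophenol | Oc1ccc(I)cc1 | starting material
8 | 4-iodophenyl pivalate | CC(C)(C)C(=O)Oc1ccc(I)cc1 | intermediate
9 | trimethylsilylacetylene | C#C[Si](C)(C)C | starting material
10 | 4-[(trimethylsilyl)ethynyl]phenyl pivalate | CC(C)(C)C(=O)Oc1ccc(C#C[Si](C)(C)C)cc1 | intermediate
11 | 4-ethynylphenyl pivalate | C#Cc1ccc(OC(=O)C(C)(C)C)cc1 | intermediate
12 | methylzinc 4-(pivaloyloxy)phenylacetylide | C[Zn]C#Cc1ccc(OC(=O)C(C)(C)C)cc1 | intermediate
13 | (1R,1'R)-1,1'-{4,5-bis(benzyloxy)-6-[(triisopropylsilyl)oxy]-1,3-phenylene}bis[3-(4-pivaloyloxyphenyl)prop-2-yn-1-ol] (C4 R, C4' R) | CC(C)(C)C(=O)Oc1ccc(C#C[C@@H](O)c2cc(c(O[Si](C(C)C)(C(C)C)C(C)C)c(OCc3ccccc3)c2OCc2ccccc2)[C@H](O)C#Cc2ccc(OC(=O)C(C)(C)C)cc2)cc1 | intermediate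
14 | (1R,1'R,2Z,2'Z)-1,1'-{4,5-bis(benzyloxy)-6-[(triisopropylsilyl)oxy]-1,3-phenylene}bis[3-(4-pivaloyloxyphenyl)prop-2-en-1-ol] | CC(C)(C)C(=O)Oc1ccc(/C=C\[C@@H](O)c2cc(c(O[Si](C(C)C)(C(C)C)C(C)C)c(OCc3ccccc3)c2OCc2ccccc2)[C@H](O)/C=C\c2ccc(OC(=O)C(C)(C)C)cc2)cc1 | intermediate
15 | bis-epoxy alcohol silyl ether: each arm an (S)-carbinol bearing a (2R,3S)-3-(4-pivaloyloxyphenyl)oxiran-2-yl group (cis-epoxide, threo; C2 S, C3 R, C4 S in both arms) | CC(C)(C)C(=O)Oc1ccc([C@@H]2O[C@@H]2[C@@H](O)c2cc(c(O[Si](C(C)C)(C(C)C)C(C)C)c(OCc3ccccc3)c2OCc2ccccc2)[C@H](O)[C@H]2O[C@H]2c2ccc(OC(=O)C(C)(C)C)cc2)cc1 | intermediate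
16 | the same bis-epoxy alcohol with free O1' phenol (C2 S, C3 R, C4 S; C2' S, C3' R, C4' S) | CC(C)(C)C(=O)Oc1ccc([C@@H]2O[C@@H]2[C@@H](O)c2cc(c(O)c(OCc3ccccc3)c2OCc2ccccc2)[C@H](O)[C@H]2O[C@H]2c2ccc(OC(=O)C(C)(C)C)cc2)cc1 | intermediate
17 | pyrogallol | Oc1cccc(O)c1O | starting material
18 | 2,2-diphenyl-1,3-benzodioxol-4-ol | Oc1cccc2OC(c3ccccc3)(c3ccccc3)Oc12 | intermediate
19 | (2'R,3'R,4'S)-7',8'-bis(benzyloxy)-2'-(4-pivaloyloxyphenyl)chroman-3',4'-diol carrying at C6' the intact epoxy alcohol arm (C2 S, C3 R, C4 S) | CC(C)(C)C(=O)Oc1ccc([C@@H]2O[C@@H]2[C@@H](O)c2cc3c(c(OCc4ccccc4)c2OCc2ccccc2)O[C@H](c2ccc(OC(=O)C(C)(C)C)cc2)[C@H](O)[C@H]3O)cc1 | intermediate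
20 | (2R,3R,4S)-7,8-bis(benzyloxy)-6-{(1S,2R,3R)-3-[(2,2-diphenyl-1,3-benzodioxol-4-yl)oxy]-1,2-dihydroxy-3-(4-pivaloyloxyphenyl)propyl}-2-(4-pivaloyloxyphenyl)chroman-3,4-diol (flavan locants: C2 R, C3 R, C4 S; 2'R, 3'R, 4'S) | CC(C)(C)C(=O)Oc1ccc([C@@H](Oc2cccc3OC(c4ccccc4)(c4ccccc4)Oc23)[C@H](O)[C@@H](O)c2cc3c(c(OCc4ccccc4)c2OCc2ccccc2)O[C@H](c2ccc(OC(=O)C(C)(C)C)cc2)[C@H](O)[C@H]3O)cc1 | intermediate
21 | 2-methoxy-2-methyl-1,3-dioxolane bridging O3 and O4 (trans-4,5-disubstituted, orthoester carbon a mixture; C2 R, C3 S, C4 S), ring F 3',4'-diol free (2'R,3'R,4'S) | CC(C)(C)C(=O)Oc1ccc([C@@H](Oc2cccc3OC(c4ccccc4)(c4ccccc4)Oc23)[C@@H]2OC(C)(OC)O[C@H]2c2cc3c(c(OCc4ccccc4)c2OCc2ccccc2)O[C@H](c2ccc(OC(=O)C(C)(C)C)cc2)[C@H](O)[C@H]3O)cc1 | intermediate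
22 | the same cyclic orthoacetate with ring F as 3',4'-diacetate (C2 R, C3 S, C4 S; 2'R, 3'S, 4'S) | CC(C)(C)C(=O)Oc1ccc([C@@H](Oc2cccc3OC(c4ccccc4)(c4ccccc4)Oc23)[C@@H]2OC(C)(OC)O[C@H]2c2cc3c(c(OCc4ccccc4)c2OCc2ccccc2)O[C@H](c2ccc(OC(=O)C(C)(C)C)cc2)[C@H](OC(C)=O)[C@H]3OC(C)=O)cc1 | intermediate
23 | trans-4,5-disubstituted 2-methyl-1,3-dioxolan-2-ylium triflate (ring D on C4, the C2 aryl ether carbon on C3) | CC(C)(C)C(=O)Oc1ccc([C@@H](Oc2cccc3OC(c4ccccc4)(c4ccccc4)Oc23)[C@@H]2O[C+](C)O[C@H]2c2cc3c(c(OCc4ccccc4)c2OCc2ccccc2)O[C@H](c2ccc(OC(=O)C(C)(C)C)cc2)[C@H](OC(C)=O)[C@H]3OC(C)=O)cc1.[O-]S(=O)(=O)C(F)(F)F | intermediate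
24 | fully protected dimer: 3,3',4'-triacetate, rings B and E as pivalates, 7',8'-dibenzyl ether, 7,8-diphenylmethylene ketal; both units 2,3-cis-3,4-trans (2R,3R,4R; 2'R,3'S,4'S) | CC(C)(C)C(=O)Oc1ccc([C@H]2Oc3c(ccc4OC(c5ccccc5)(c5ccccc5)Oc34)[C@H](c3cc4c(c(OCc5ccccc5)c3OCc3ccccc3)O[C@H](c3ccc(OC(=O)C(C)(C)C)cc3)[C@H](OC(C)=O)[C@H]4OC(C)=O)[C@H]2OC(C)=O)cc1 | intermediate
25 | dimer with free 3-, 3'-, 4'-hydroxyls and free ring B and E phenols, 7',8'-dibenzyl ether and 7,8-diphenylmethylene ketal kept (2R,3R,4R; 2'R,3'R,4'S) | Oc1ccc([C@H]2Oc3c(ccc4OC(c5ccccc5)(c5ccccc5)Oc34)[C@H](c3cc4c(c(OCc5ccccc5)c3OCc3ccccc3)O[C@H](c3ccc(O)cc3)[C@H](O)[C@H]4O)[C@H]2O)cc1 | intermediate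
26 | CNP0391561.3: (2R,3R,4S)-2-(4-hydroxyphenyl)-4-[(2R,3R,4S)-3,4,7,8-tetrahydroxy-2-(4-hydroxyphenyl)chroman-6-yl]chroman-3,7,8-triol | Oc1ccc([C@H]2Oc3c(ccc(O)c3O)[C@H](c3cc4c(c(O)c3O)O[C@H](c3ccc(O)cc3)[C@H](O)[C@H]4O)[C@H]2O)cc1 | target

## Step count and risks

Total step count: 18. Longest linear sequence: 14 steps (steps 1–5, 9–12, 14–18, from compound 1).

Steps most likely to fail:

1. Step 16 (key step). Ionisation at C4 may run ahead of ring closure, so that an open benzylic cation loses the stereochemical control; the arene may add to the cationic orthoester carbon instead of C4; or the 4'-acetate may ionise in competition.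
Fallback (known chemistry): it sets out from 22 and comes back at 25. Me3SiCl in CH2Cl2 should open the orthoester with chloride at the benzylic C4 (inversion) to give the 4-chloro 3,3',4'-triacetate F1. K2CO3 in MeOH at 0 °C should then remove the acetates and let the C3 alkoxide displace chloride (second inversion at C4), giving the trans-3,4-epoxide 3',4'-diol F2 with both diol configurations retained. Ac2O/pyridine re-protects ring F as the trans-3,4-epoxide 3',4'-diacetate F3. An epoxy-arene cyclisation (hexafluoroisopropanol at rt, or catalytic BF3·OEt2 at −78 °C), the known closure of aryl glycidyl ethers to trans-4-arylchroman-3-ols, should let C4a open the epoxide at C4 with inversion and give the ring C closed 3-hydroxy flavan F4 (3,4-trans). LiAlH4 under the conditions of step 17 then removes the remaining esters and gives 25.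

2. Step 14. The internal phenol may close in the five-membered exo mode at C3' instead of the six-membered endo mode; the intermolecular opening of the hindered cis-epoxide by 18 may stall, or isopropoxide may be transferred instead of the aryloxide.
Fallback: it sets out from 16 and comes back at 20. The one-pot titanium template is given up and the two openings are run as separate, fluoride-base-promoted operations. CsF in DMF at rt without external nucleophile should close ring F alone, by phenoxide attack at the benzylic C2' distal to the carbinol, and the ring F epoxy alcohol 19 is isolated. Compound 19 is then heated with 18 and CsF in DMF at 50 °C, the anionic benzylic opening known for 3-aryl glycidols and phenols, to give 20. No compound outside the compound list is made (F0).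

3. Step 9. Facial selectivity may be insufficient at one or both formyl groups (one is flanked by the bulky silyloxy group), or conversion of the second aldehyde may be incomplete, which would erode every later stereocentre.
Fallback: it sets out from 6 and 11 and comes back at 13. The lithium acetylide of 11 (LiN(SiMe3)2, THF, −78 °C) adds to both formyl groups without stereocontrol and gives the bis-propargylic alcohol as a stereoisomer mixture F5. MnO2 in CH2Cl2 at rt oxidises both carbinols to the bis-ynone F6. A twofold Corey–Bakshi–Shibata reduction ((S)-2-methyl-oxazaborolidine, catecholborane, toluene, −78 °C), with ring D as the large group, should then set both carbinols R under reagent control and deliver 13.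

Further compounds
F1 | step 16 | 4-chloro 3,3',4'-triacetate (chlorine at C4 anti to the 3-acetoxy group, C4 inverted relative to 22) | CC(C)(C)C(=O)Oc1ccc([C@@H](Oc2cccc3OC(c4ccccc4)(c4ccccc4)Oc23)[C@H](OC(C)=O)[C@H](Cl)c2cc3c(c(OCc4ccccc4)c2OCc2ccccc2)O[C@H](c2ccc(OC(=O)C(C)(C)C)cc2)[C@H](OC(C)=O)[C@H]3OC(C)=O)cc1
F2 | step 16 | trans-3,4-epoxide 3',4'-diol | CC(C)(C)C(=O)Oc1ccc([C@@H](Oc2cccc3OC(c4ccccc4)(c4ccccc4)Oc23)[C@@H]2O[C@H]2c2cc3c(c(OCc4ccccc4)c2OCc2ccccc2)O[C@H](c2ccc(OC(=O)C(C)(C)C)cc2)[C@H](O)[C@H]3O)cc1
F3 | step 16 | trans-3,4-epoxide 3',4'-diacetate | CC(C)(C)C(=O)Oc1ccc([C@@H](Oc2cccc3OC(c4ccccc4)(c4ccccc4)Oc23)[C@@H]2O[C@H]2c2cc3c(c(OCc4ccccc4)c2OCc2ccccc2)O[C@H](c2ccc(OC(=O)C(C)(C)C)cc2)[C@H](OC(C)=O)[C@H]3OC(C)=O)cc1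
F4 | step 16 | ring C closed 3-hydroxy flavan (3,4-trans) with 3',4'-diacetate and both pivalates | CC(C)(C)C(=O)Oc1ccc([C@H]2Oc3c(ccc4OC(c5ccccc5)(c5ccccc5)Oc34)[C@H](c3cc4c(c(OCc5ccccc5)c3OCc3ccccc3)O[C@H](c3ccc(OC(=O)C(C)(C)C)cc3)[C@H](OC(C)=O)[C@H]4OC(C)=O)[C@H]2O)cc1
F0 | step 14 | none | none
F5 | step 9 | bis-propargylic alcohol as a stereoisomer mixture | CC(C)(C)C(=O)Oc1ccc(C#CC(O)c2cc(c(O[Si](C(C)C)(C(C)C)C(C)C)c(OCc3ccccc3)c2OCc2ccccc2)C(O)C#Cc2ccc(OC(=O)C(C)(C)C)cc2)cc1
F6 | step 9 | bis-ynone | CC(C)(C)C(=O)Oc1ccc(C#CC(=O)c2cc(c(O[Si](C(C)C)(C(C)C)C(C)C)c(OCc3ccccc3)c2OCc2ccccc2)C(=O)C#Cc2ccc(OC(=O)C(C)(C)C)cc2)cc1
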